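**Retrosynthetic overview**

1. Atoms carry the numbers 1–38 of the target SMILES. The route rests on C33, the tertiary acetate carbon, lying β to C18 through C19 inside the right cyclohexane (C19, C20, C30, C31, C32, C33) with C18 and O35 cis: C19–C33 is an aldol retron, closed by a samarium Reformatsky reaction onto a finished oxepane.
2. C16–C17 joins the halves: Negishi coupling of a right-half C17 alkylzinc with a left-half C16 enol triflate; hydroboration, oxidation and methylenation then give C16–H and C2=C1.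
3. Each oxepane (O6, C7, C10, C12, C13, C14, C5 and O29, C26, C24, C23, C22, C20, C30) comes from 7-endo opening of an (S)-epoxide by the neighbouring carbinol; each carbinol/quaternary pair (C5/C14, C30/C20) is set in one catalytic asymmetric nerylboration of an aldehyde.
4. The left carbocycle (C2, C3, C4, C5, C14, C16) closes by ring-closing metathesis and is taken on to the C16 ketone.
5. Ring order: left oxepane, left carbocycle; right oxepane, right carbocycle (key step); union; C24 oxidation and C10 release.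

Key step: step 22

Remark: (R)-TRIP and the L-fructose-derived Shi ketone are taken as purchasable catalysts; C24 is carried as the (S) silyl ether although its configuration is lost in step 34; ring locants in names are those of oxepane or 1-benzoxepine.

**Shared reagent**

Step 1
Reactants: 1 nerol
Product: 2 neryl chloride
Conditions: NCS, Me2S, CH2Cl2, −40 → 0 °C
Reagents that add atoms: N-chlorosuccinimide, O=C1CCC(=O)N1Cl
Why: Corey–Kim-type allylic chlorination displaces the alkoxysulfonium ion by SN2 at the primary carbon, so the Z alkene should be kept without allylic transposition.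

Step 2
Reactants: 2 neryl chloride
Product: 3 neryl pinacolboronate
Conditions: B2pin2, Pd2(dba)3 (1 mol%), THF, 60 °C
Reagents that add atoms: bis(pinacolato)diboron, CC1(C)OB(OC1(C)C)B1OC(C)(C)C(C)(C)O1
Why: Pd(0)-catalysed Miyaura-type borylation of the allylic chloride through a π-allylpalladium species places boron on the primary terminus, and the Z geometry should persist because isomerisation through the tertiary σ-allyl is slow.

**Left half**

Step 3
Reactants: 3 neryl pinacolboronate; 4 pent-4-enal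
Product: 5 left homoallylic alcohol
Conditions: (R)-TRIP (5 mol%), 4 Å MS, PhMe, 0 °C; aq. NaHCO3
Reagents that add atoms: none
Why: Chiral phosphoric acid-catalysed allylboration through a Zimmerman–Traxler chair adds the γ-carbon of the boronate to the Re face of the aldehyde (C5, S), and the Z-placed homoprenyl chain ends syn to the new hydroxyl, which sets the quaternary C14 (S) with its methyl and vinyl groups.

Step 4
Reactants: 5 left homoallylic alcohol
Product: 6 left epoxy alcohol
Conditions: L-fructose-derived Shi ketone (30 mol%), Oxone, K2CO3, Bu4NHSO4, MeCN/CH2(OMe)2, aq. Na2B4O7–EDTA, 0 °C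
Reagents that add atoms: Oxone (potassium peroxymonosulfate), [K+].[O-]S(=O)(=O)OO
Why: Shi epoxidation with the chiral dioxirane reacts only at the electron-rich trisubstituted alkene and should give the (S)-epoxide, which fixes C10.

Step 5
Reactants: 6 left epoxy alcohol
Product: 7 left oxepanol
Conditions: BF3·OEt2 (10 mol%), CH2Cl2, −78 → −40 °C
Reagents that add atoms: none
Why: Lewis acid-activated epoxide-opening cycloetherification: the C5 hydroxyl attacks the tertiary carbon C7, where positive charge builds up (7-endo, Markovnikov), so the oxepane closes with the C10–O bond untouched and C10 stays S.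

Step 6
Reactants: 7 left oxepanol
Product: 8 left PMB ether
Conditions: NaH, PMBCl, Bu4NI (cat.), DMF, 0 °C → rt
Reagents that add atoms: 4-methoxybenzyl chloride, COc1ccc(CCl)cc1
Why: Williamson etherification of the secondary alkoxide gives a PMB ether that can later be removed oxidatively beside the silyl ether, the acetate and the alkene.

Step 7
Reactants: 8 left PMB ether
Product: 9 bicyclic cyclohexene
Conditions: Grubbs II (3 mol%), CH2Cl2, 40 °C
Reagents that add atoms: none
Why: Ring-closing metathesis between the butenyl and vinyl groups, initiated at the unhindered butenyl alkene, forms the six-membered ring C2–C3–C4–C5–C14–C16 and expels ethene.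

Step 8
Reactants: 9 bicyclic cyclohexene
Product: 10 bicyclic epoxide
Conditions: mCPBA, NaHCO3, CH2Cl2, 0 °C
Reagents that add atoms: 3-chloroperbenzoic acid, OOC(=O)c1cccc(Cl)c1
Why: Prilezhaev epoxidation should occur on the face opposite the axial C14 methyl, as with other cyclohexenes next to an angular methyl.

Step 9
Reactants: 10 bicyclic epoxide
Product: 11 C16 alcohol
Conditions: LiAlH4, THF, 0 °C → reflux
Reagents that add atoms: none
Why: Hydride opens the epoxide trans-diaxially (Fürst–Plattner rule) at C2, the carbon away from the quaternary centre, which leaves the oxygen on C16.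

Step 10
Reactants: 11 C16 alcohol
Product: 12 C16 ketone
Conditions: DMP, NaHCO3, CH2Cl2, rt
Reagents that add atoms: none
Why: Dess–Martin oxidation of the secondary alcohol is neutral and leaves the PMB ether and the oxepane untouched.

Step 11
Reactants: 12 C16 ketone
Product: 14 left C16 enol triflate, via potassium enolate 13 (not isolated)
Conditions: KHMDS, THF, −78 °C; then PhNTf2, −78 → 0 °C
Reagents that add atoms: N-phenylbis(trifluoromethanesulfonimide), O=S(=O)(N(c1ccccc1)S(=O)(=O)C(F)(F)F)C(F)(F)F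
Why: The ketone can enolise only towards C2 because C14 is quaternary, so deprotonation and O-sulfonylation of the enolate give a single C16=C2 enol triflate.

**Right half**

Step 12
Reactants: 15 2-(2-bromoethyl)-2-methyl-1,3-dioxolane
Product: 17 ketal aldehyde, via Grignard reagent 16 (not isolated)
Conditions: Mg, THF, 30 °C; then DMF, 0 °C; aq. NH4Cl
Reagents that add atoms: N,N-dimethylformamide, CN(C)C=O
Why: Bouveault aldehyde synthesis: the Grignard reagent adds once to DMF and the hemiaminal salt releases the aldehyde on mild work-up with the ketal intact.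

Step 13
Reactants: 3 neryl pinacolboronate; 17 ketal aldehyde
Product: 18 right homoallylic alcohol
Conditions: (R)-TRIP (5 mol%), 4 Å MS, PhMe, 0 °C; aq. NaHCO3
Reagents that add atoms: none
Why: The same chiral phosphoric acid-catalysed allylboration through a Zimmerman–Traxler chair sets C30 (S) by Re-face attack and the quaternary C20 (S) by the syn placement of the Z homoprenyl chain.

Step 14
Reactants: 18 right homoallylic alcohol
Product: 19 right epoxy alcohol
Conditions: L-fructose-derived Shi ketone (30 mol%), Oxone, K2CO3, Bu4NHSO4, MeCN/CH2(OMe)2, aq. Na2B4O7–EDTA, 0 °C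
Reagents that add atoms: Oxone (potassium peroxymonosulfate), [K+].[O-]S(=O)(=O)OO
Why: Shi epoxidation is selective for the trisubstituted alkene under basic conditions that spare the ketal, and should give the (S)-epoxide at C24.

Step 15
Reactants: 19 right epoxy alcohol
Product: 20 right oxepanol
Conditions: BF3·OEt2 (10 mol%), CH2Cl2, −78 → −40 °C
Reagents that add atoms: none
Why: Lewis acid-activated epoxide-opening cycloetherification by the C30 hydroxyl at the tertiary C26 (7-endo, Markovnikov) closes the oxepane, the epoxide being far more easily ionised than the dioxolane at this temperature.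

Step 16
Reactants: 20 right oxepanol
Product: 21 right TBS ether
Conditions: TBSCl, imidazole, DMAP (cat.), DMF, 50 °C
Reagents that add atoms: tert-butyldimethylsilyl chloride, CC(C)(C)[Si](C)(C)Cl
Why: Imidazole-promoted silylation of the only free hydroxyl protects C24 for the reductive, basic and organometallic steps that follow.

Step 17
Reactants: 21 right TBS ether
Product: 23 C18 primary alcohol, via B-alkyl-9-BBN 22 (not isolated)
Conditions: 9-BBN, THF, 0 → 50 °C; then aq. NaOH, H2O2, 0 °C → rt
Reagents that add atoms: hydrogen peroxide, OO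
Why: Anti-Markovnikov hydroboration of the vinyl group with 9-BBN and oxidation with retention turn C19=C18 into C19H2–C18H2OH.

Step 18
Reactants: 23 C18 primary alcohol
Product: 24 C18 carboxylic acid
Conditions: TEMPO (cat.), NaOCl (cat.), NaClO2, MeCN/phosphate buffer pH 6.7, 35 °C
Reagents that add atoms: sodium chlorite, [Na+].[O-]Cl=O
Why: TEMPO/hypochlorite oxidation to the aldehyde and chlorite (Pinnick-type) oxidation to the acid run near neutral pH, which the ketal and the silyl ether tolerate.

Step 19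
Reactants: 24 C18 carboxylic acid
Product: 25 methyl ester
Conditions: MeI, K2CO3, DMF, rt
Reagents that add atoms: iodomethane, CI
Why: SN2 O-alkylation of the carboxylate gives the methyl ester without acid.

Step 20
Reactants: 25 methyl ester
Product: 28 bromo ester ketal, via lithium enolate 26 (not isolated), via silyl ketene acetal 27 (not isolated)
Conditions: LDA, THF, −78 °C; TMSCl; then NBS, −78 → 0 °C
Reagents that add atoms: N-bromosuccinimide, O=C1CCC(=O)N1Br
Why: Ester enolisation at C19 (the only acidic site while the ketone is masked), O-silylation and electrophilic bromination of the ketene acetal give the α-bromo ester as a C19 epimer mixture, which is of no consequence.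

Step 21
Reactants: 28 bromo ester ketal
Product: 29 bromo keto ester
Conditions: PPTS, acetone/H2O, 60 °C
Reagents that add atoms: water, O
Why: Mild acid-catalysed ketal hydrolysis frees the C33 methyl ketone while the hindered TBS ether and the bromo ester survive.

Step 22
Reactants: 29 bromo keto ester
Product: 30 bicyclic cis-β-hydroxy ester
Conditions: SmI2 (2.5 equiv), THF, −78 °C; sat. aq. NH4Cl at −78 °C
Reagents that add atoms: none
Why: SmI2 reduces the C19–Br bond in two one-electron steps to a samarium(III) ester enolate at C19 only (the methyl ketone is not reduced at −78 °C without additives), and this enolate adds to the C33 ketone; the closest known reaction type is the samarium diiodide intramolecular Reformatsky reaction of α-halo esters with ketones. The cyclohexane (C19, C20, C30, C31, C32, C33) closes in a 6-(enolexo)-exo-trig mode through a chair in which the oxepane bonds C20–C22 and C30–O29 are equatorial and the C21 methyl is axial. C33 is controlled by that axial methyl: the ketone turns its samarium-bound oxygen axial so that the C34 methyl avoids a 1,3-diaxial clash with C21. C19 is controlled by the chelate: samarium can bridge the enolate oxygen and an axial O35 only if C18 is equatorial, which puts C18 and O35 cis. Both C19 bromide epimers give the same planar enolate, so the mixture converges, and the existing C20 and C30 centres fix the absolute sense. The step needs chemoselectivity (enolate formation ahead of ketyl formation, no protonation before closure) and cis diastereoselectivity; the first is secured by the much easier reduction of the α-bromo ester under aprotic conditions, the second by the chelated chair.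

Step 23
Reactants: 30 bicyclic cis-β-hydroxy ester
Product: 31 bicyclic 1,3-diol
Conditions: LiAlH4, Et2O, 0 °C → rt
Reagents that add atoms: none
Why: Hydride reduction of the ester to the C18 primary alcohol is placed before acetylation because a tertiary acetate would not survive a hydride strong enough for this hindered ester.

Step 24
Reactants: 31 bicyclic 1,3-diol
Product: 32 β-hydroxy aldehyde
Conditions: DMP, NaHCO3, CH2Cl2, 0 °C
Reagents that add atoms: none
Why: Dess–Martin oxidation can only touch the primary alcohol, and the buffered neutral medium avoids retro-aldol cleavage and epimerisation at C19.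

Step 25
Reactants: 32 β-hydroxy aldehyde
Product: 33 vinyl carbinol
Conditions: Ph3PCH3Br, KOtBu, THF, 0 °C
Reagents that add atoms: methyltriphenylphosphonium bromide, C[P+](c1ccccc1)(c1ccccc1)c1ccccc1.[Br-]
Why: Wittig methylenation of the aldehyde adds C17; the small ylide reaches the hindered carbonyl and the free tertiary hydroxyl is tolerated.

Step 26
Reactants: 33 vinyl carbinol
Product: 34 vinyl acetate
Conditions: AcCl, PhNMe2, CH2Cl2, 0 °C → rt
Reagents that add atoms: acetyl chloride, CC(Cl)=O
Why: O-Acylation with acetyl chloride buffered by N,N-dimethylaniline is a standard way to acetylate hindered axial tertiary alcohols without ionising them, and it installs the C33 acetate of the target.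

Step 27
Reactants: 34 vinyl acetate
Product: 36 C17 primary alcohol, via B-alkyl-9-BBN 35 (not isolated)
Conditions: 9-BBN, THF, 0 → 50 °C; then NaBO3·4H2O, H2O, rt
Reagents that add atoms: sodium perborate, [Na+].[Na+].O[B-]1(O)OO[B-](O)(O)OO1
Why: Anti-Markovnikov hydroboration of the vinyl group and mild perborate oxidation give the C17 alcohol without hydrolysing the acetate.

Step 28
Reactants: 36 C17 primary alcohol
Product: 37 C17 iodide
Conditions: I2, PPh3, imidazole, CH2Cl2, 0 °C → rt
Reagents that add atoms: iodine, II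
Why: Appel-type iodination displaces the alkoxyphosphonium ion by iodide in an SN2 step at the unhindered primary carbon.

**Union and end game**

Step 29
Reactants: 37 C17 iodide; 14 left C16 enol triflate
Product: 39 coupled C16=C2 alkene, via alkylzinc iodide 38 (not isolated)
Conditions: Zn dust (BrCH2CH2Br, TMSCl), LiCl, THF, 40 °C; then 14, Pd(dppf)Cl2 (5 mol%), THF/NMP, 50 °C
Reagents that add atoms: none
Why: Zinc insertion into the primary C–I bond tolerates the acetate, and Negishi coupling with the enol triflate (oxidative addition, transmetalation, reductive elimination) forms the C16–C17 bond.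

Step 30
Reactants: 39 coupled C16=C2 alkene
Product: 41 C2 alcohol, via C2 alkylborane 40 (not isolated)
Conditions: BH3·THF, THF, 0 °C → rt; then NaBO3·4H2O, H2O, rt
Reagents that add atoms: sodium perborate, [Na+].[Na+].O[B-]1(O)OO[B-](O)(O)OO1
Why: Hydroboration of the trisubstituted alkene puts boron on the less substituted C2 and hydrogen on C16 by syn addition from the face opposite the axial C14 methyl, which sets C16 with its side chain equatorial, and the oxidation proceeds with retention.

Step 31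
Reactants: 41 C2 alcohol
Product: 42 C2 ketone
Conditions: DMP, NaHCO3, CH2Cl2, rt
Reagents that add atoms: none
Why: Dess–Martin oxidation gives the ketone under neutral conditions, and C16 already holds the equatorial side chain and so has no drive to epimerise.

Step 32
Reactants: 42 C2 ketone
Product: 43 exocyclic alkene
Conditions: Zn, CH2Br2, TiCl4, THF/CH2Cl2, 0 °C → rt
Reagents that add atoms: dibromomethane, BrCBr
Why: Takai–Lombardo methylenation with the non-basic gem-dizinc/titanium reagent converts the ketone into C2=C1 without enolising C16 and without attacking the acetate.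

Step 33
Reactants: 43 exocyclic alkene
Product: 44 C24 alcohol
Conditions: HF·pyridine, pyridine, THF, 0 °C → rt
Reagents that add atoms: none
Why: Fluoride-mediated desilylation cleaves the Si–O bond of the TBS ether while the PMB ether, the acetate and the alkene are stable.

Step 34
Reactants: 44 C24 alcohol
Product: 45 C24 ketone
Conditions: DMP, NaHCO3, CH2Cl2, rt
Reagents that add atoms: none
Why: Dess–Martin oxidation of the only free hydroxyl gives the oxepanone of the target.

Step 35
Reactants: 45 C24 ketone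
Product: 46 target CNP0148623.1
Conditions: DDQ, CH2Cl2/pH 7 buffer, 0 °C
Reagents that add atoms: none
Why: Oxidative PMB cleavage (hydride abstraction by DDQ, then hydrolysis of the oxocarbenium ion) frees the C10 alcohol, and no other group in the molecule is oxidised by DDQ.

**Compound list**

1 | nerol, (2Z)-3,7-dimethylocta-2,6-dien-1-ol | OC/C=C(C)\CCC=C(C)C | starting material
2 | neryl chloride, (2Z)-1-chloro-3,7-dimethylocta-2,6-diene | ClC/C=C(C)\CCC=C(C)C | intermediate
3 | neryl pinacolboronate, 2-[(2Z)-3,7-dimethylocta-2,6-dien-1-yl]-4,4,5,5-tetramethyl-1,3,2-dioxaborolane | CC(C)=CCC/C(C)=C\CB1OC(C)(C)C(C)(C)O1 | intermediate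
4 | pent-4-enal | C=CCCC=O | starting material
5 | (5S,6S)-6-ethenyl-6,10-dimethylundeca-1,9-dien-5-ol | C=CCC[C@H](O)[C@](C)(C=C)CCC=C(C)C | intermediate
6 | (5S,6S)-8-[(2S)-3,3-dimethyloxiran-2-yl]-6-ethenyl-6-methyloct-1-en-5-ol | C=CCC[C@H](O)[C@](C)(C=C)CC[C@@H]1OC1(C)C | intermediate
7 | (3S,6S,7S)-7-(but-3-en-1-yl)-6-ethenyl-2,2,6-trimethyloxepan-3-ol | C=CCC[C@@H]1OC(C)(C)[C@@H](O)CC[C@@]1(C)C=C | intermediate
8 | (3S,6S,7S)-7-(but-3-en-1-yl)-6-ethenyl-3-[(4-methoxybenzyl)oxy]-2,2,6-trimethyloxepane | C=CCC[C@@H]1OC(C)(C)[C@@H](OCc2ccc(OC)cc2)CC[C@@]1(C)C=C | intermediate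
9 | (3S,5aS,9aS)-3-[(4-methoxybenzyl)oxy]-2,2,5a-trimethyl-2,3,4,5,5a,8,9,9a-octahydro-1-benzoxepine (trans-fused) | C1=CCC[C@@H]2OC(C)(C)[C@@H](OCc3ccc(OC)cc3)CC[C@]21C | intermediate
10 | (3S,5aR,6R,7S,9aS)-6,7-epoxy-3-[(4-methoxybenzyl)oxy]-2,2,5a-trimethyldecahydro-1-benzoxepine (oxirane anti to the 5a-methyl) | C1C[C@@H]2OC(C)(C)[C@@H](OCc3ccc(OC)cc3)CC[C@@]2(C)[C@H]2O[C@@H]12 | intermediate
11 | (3S,5aS,6S,9aS)-3-[(4-methoxybenzyl)oxy]-2,2,5a-trimethyldecahydro-1-benzoxepin-6-ol | C1C[C@@H]2OC(C)(C)[C@@H](OCc3ccc(OC)cc3)CC[C@@]2(C)[C@@H](O)C1 | intermediate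
12 | (3S,5aR,9aS)-3-[(4-methoxybenzyl)oxy]-2,2,5a-trimethyloctahydro-1-benzoxepin-6(2H)-one | C1C[C@@H]2OC(C)(C)[C@@H](OCc3ccc(OC)cc3)CC[C@@]2(C)C(=O)C1 | intermediate
13 | potassium enolate of 12 (O–K on C16, C16=C2) | C1C[C@@H]2OC(C)(C)[C@@H](OCc3ccc(OC)cc3)CC[C@@]2(C)C(O[K])=C1 | intermediate (not isolated)
14 | (3S,5aR,9aS)-3-[(4-methoxybenzyl)oxy]-2,2,5a-trimethyl-2,3,4,5,5a,8,9,9a-octahydro-1-benzoxepin-6-yl trifluoromethanesulfonate | C1C[C@@H]2OC(C)(C)[C@@H](OCc3ccc(OC)cc3)CC[C@@]2(C)C(OS(=O)(=O)C(F)(F)F)=C1 | intermediate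
15 | 2-(2-bromoethyl)-2-methyl-1,3-dioxolane | CC1(CCBr)OCCO1 | starting material
16 | [2-(2-methyl-1,3-dioxolan-2-yl)ethyl]magnesium bromide | CC1(CC[Mg]Br)OCCO1 | intermediate (not isolated)
17 | 3-(2-methyl-1,3-dioxolan-2-yl)propanal | CC1(CCC=O)OCCO1 | intermediate
18 | (3S,4S)-4-ethenyl-4,8-dimethyl-1-(2-methyl-1,3-dioxolan-2-yl)non-7-en-3-ol | CC1(CC[C@H](O)[C@](C)(C=C)CCC=C(C)C)OCCO1 | intermediate
19 | (3S,4S)-6-[(2S)-3,3-dimethyloxiran-2-yl]-4-ethenyl-4-methyl-1-(2-methyl-1,3-dioxolan-2-yl)hexan-3-ol | CC1(CC[C@H](O)[C@](C)(C=C)CC[C@@H]2OC2(C)C)OCCO1 | intermediate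
20 | (3S,6S,7S)-6-ethenyl-2,2,6-trimethyl-7-[2-(2-methyl-1,3-dioxolan-2-yl)ethyl]oxepan-3-ol | C=C[C@]1(C)CC[C@H](O)C(C)(C)O[C@H]1CCC1(C)OCCO1 | intermediate
21 | tert-butyldimethylsilyl ether of 20, (3S,6S,7S) | C=C[C@]1(C)CC[C@H](O[Si](C)(C)C(C)(C)C)C(C)(C)O[C@H]1CCC1(C)OCCO1 | intermediate
22 | B-alkyl-9-BBN adduct of 21 (boron on C18) | C1CC2CCCC(C1)B2CC[C@]1(C)CC[C@H](O[Si](C)(C)C(C)(C)C)C(C)(C)O[C@H]1CCC1(C)OCCO1 | intermediate (not isolated)
23 | 2-[(3S,6S,7S)-3-(tert-butyldimethylsilyloxy)-2,2,6-trimethyl-7-[2-(2-methyl-1,3-dioxolan-2-yl)ethyl]oxepan-6-yl]ethan-1-ol | OCC[C@]1(C)CC[C@H](O[Si](C)(C)C(C)(C)C)C(C)(C)O[C@H]1CCC1(C)OCCO1 | intermediate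
24 | [(3S,6S,7S)-3-(tert-butyldimethylsilyloxy)-2,2,6-trimethyl-7-[2-(2-methyl-1,3-dioxolan-2-yl)ethyl]oxepan-6-yl]acetic acid | OC(=O)C[C@]1(C)CC[C@H](O[Si](C)(C)C(C)(C)C)C(C)(C)O[C@H]1CCC1(C)OCCO1 | intermediate
25 | methyl ester of 24 | COC(=O)C[C@]1(C)CC[C@H](O[Si](C)(C)C(C)(C)C)C(C)(C)O[C@H]1CCC1(C)OCCO1 | intermediate
26 | lithium enolate of 25 | COC(O[Li])=C[C@]1(C)CC[C@H](O[Si](C)(C)C(C)(C)C)C(C)(C)O[C@H]1CCC1(C)OCCO1 | intermediate (not isolated)
27 | methyl trimethylsilyl ketene acetal of 25 | COC(O[Si](C)(C)C)=C[C@]1(C)CC[C@H](O[Si](C)(C)C(C)(C)C)C(C)(C)O[C@H]1CCC1(C)OCCO1 | intermediate (not isolated)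
28 | methyl (2RS)-2-bromo-2-[(3S,6R,7S)-3-(tert-butyldimethylsilyloxy)-2,2,6-trimethyl-7-[2-(2-methyl-1,3-dioxolan-2-yl)ethyl]oxepan-6-yl]acetate | COC(=O)C(Br)[C@]1(C)CC[C@H](O[Si](C)(C)C(C)(C)C)C(C)(C)O[C@H]1CCC1(C)OCCO1 | intermediate
29 | methyl (2RS)-2-bromo-2-[(3S,6R,7S)-3-(tert-butyldimethylsilyloxy)-2,2,6-trimethyl-7-(3-oxobutyl)oxepan-6-yl]acetate | COC(=O)C(Br)[C@]1(C)CC[C@H](O[Si](C)(C)C(C)(C)C)C(C)(C)O[C@H]1CCC(C)=O | intermediate
30 | methyl (3S,5aS,6S,7R,9aS)-3-(tert-butyldimethylsilyloxy)-7-hydroxy-2,2,5a,7-tetramethyldecahydro-1-benzoxepine-6-carboxylate | COC(=O)[C@H]1[C@]2(C)CC[C@H](O[Si](C)(C)C(C)(C)C)C(C)(C)O[C@H]2CC[C@@]1(C)O | intermediate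
31 | (3S,5aS,6R,7R,9aS)-3-(tert-butyldimethylsilyloxy)-6-(hydroxymethyl)-2,2,5a,7-tetramethyldecahydro-1-benzoxepin-7-ol | OC[C@H]1[C@]2(C)CC[C@H](O[Si](C)(C)C(C)(C)C)C(C)(C)O[C@H]2CC[C@@]1(C)O | intermediate
32 | (3S,5aS,6S,7R,9aS)-3-(tert-butyldimethylsilyloxy)-7-hydroxy-2,2,5a,7-tetramethyldecahydro-1-benzoxepine-6-carbaldehyde | O=C[C@H]1[C@]2(C)CC[C@H](O[Si](C)(C)C(C)(C)C)C(C)(C)O[C@H]2CC[C@@]1(C)O | intermediate
33 | (3S,5aS,6S,7R,9aS)-3-(tert-butyldimethylsilyloxy)-6-ethenyl-2,2,5a,7-tetramethyldecahydro-1-benzoxepin-7-ol | C=C[C@H]1[C@]2(C)CC[C@H](O[Si](C)(C)C(C)(C)C)C(C)(C)O[C@H]2CC[C@@]1(C)O | intermediate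
34 | acetate of 33 at the tertiary hydroxyl, (3S,5aS,6S,7R,9aS) | C=C[C@H]1[C@]2(C)CC[C@H](O[Si](C)(C)C(C)(C)C)C(C)(C)O[C@H]2CC[C@@]1(C)OC(C)=O | intermediate
35 | B-alkyl-9-BBN adduct of 34 (boron on C17) | C1CC2CCCC(C1)B2CC[C@H]1[C@]2(C)CC[C@H](O[Si](C)(C)C(C)(C)C)C(C)(C)O[C@H]2CC[C@@]1(C)OC(C)=O | intermediate (not isolated)
36 | (3S,5aS,6S,7R,9aS)-3-(tert-butyldimethylsilyloxy)-6-(2-hydroxyethyl)-2,2,5a,7-tetramethyldecahydro-1-benzoxepin-7-yl acetate | OCC[C@H]1[C@]2(C)CC[C@H](O[Si](C)(C)C(C)(C)C)C(C)(C)O[C@H]2CC[C@@]1(C)OC(C)=O | intermediate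
37 | (3S,5aS,6S,7R,9aS)-3-(tert-butyldimethylsilyloxy)-6-(2-iodoethyl)-2,2,5a,7-tetramethyldecahydro-1-benzoxepin-7-yl acetate | ICC[C@H]1[C@]2(C)CC[C@H](O[Si](C)(C)C(C)(C)C)C(C)(C)O[C@H]2CC[C@@]1(C)OC(C)=O | intermediate
38 | alkylzinc iodide from 37 (zinc on C17) | I[Zn]CC[C@H]1[C@]2(C)CC[C@H](O[Si](C)(C)C(C)(C)C)C(C)(C)O[C@H]2CC[C@@]1(C)OC(C)=O | intermediate (not isolated)
39 | coupled alkene: right-half acetate 37 with iodine replaced by C16 of the left-half 6,7-ene (PMB ether); stereocentres as in 14 and 37 | C1C[C@@H]2OC(C)(C)[C@@H](OCc3ccc(OC)cc3)CC[C@@]2(C)C(=C1)CC[C@H]1[C@]2(C)CC[C@H](O[Si](C)(C)C(C)(C)C)C(C)(C)O[C@H]2CC[C@@]1(C)OC(C)=O | intermediate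
40 | C2 alkylborane from 39 (BH2 on C2 and H on C16, both on the face anti to the C14 methyl) | B[C@H]1CC[C@@H]2OC(C)(C)[C@@H](OCc3ccc(OC)cc3)CC[C@@]2(C)[C@@H]1CC[C@H]1[C@]2(C)CC[C@H](O[Si](C)(C)C(C)(C)C)C(C)(C)O[C@H]2CC[C@@]1(C)OC(C)=O | intermediate (not isolated)
41 | C2 alcohol: left unit (3S,5aS,6S,7S,9aS)-7-hydroxy-3-(PMB-oxy)-2,2,5a-trimethyldecahydro-1-benzoxepin-6-yl joined by CH2CH2 to C6 of the right unit of 36 | O[C@H]1CC[C@@H]2OC(C)(C)[C@@H](OCc3ccc(OC)cc3)CC[C@@]2(C)[C@@H]1CC[C@H]1[C@]2(C)CC[C@H](O[Si](C)(C)C(C)(C)C)C(C)(C)O[C@H]2CC[C@@]1(C)OC(C)=O | intermediate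
42 | C2 ketone of 41 (left unit 7-oxo, 6S) | O=C1CC[C@@H]2OC(C)(C)[C@@H](OCc3ccc(OC)cc3)CC[C@@]2(C)[C@@H]1CC[C@H]1[C@]2(C)CC[C@H](O[Si](C)(C)C(C)(C)C)C(C)(C)O[C@H]2CC[C@@]1(C)OC(C)=O | intermediate
43 | C2 methylidene compound (target with C10–OPMB and C24–OTBS in place of C10–OH and C24=O) | C=C1CC[C@@H]2OC(C)(C)[C@@H](OCc3ccc(OC)cc3)CC[C@@]2(C)[C@@H]1CC[C@H]1[C@]2(C)CC[C@H](O[Si](C)(C)C(C)(C)C)C(C)(C)O[C@H]2CC[C@@]1(C)OC(C)=O | intermediate
44 | C24 (S)-alcohol of 43 (TBS removed) | C=C1CC[C@@H]2OC(C)(C)[C@@H](OCc3ccc(OC)cc3)CC[C@@]2(C)[C@@H]1CC[C@H]1[C@]2(C)CC[C@H](O)C(C)(C)O[C@H]2CC[C@@]1(C)OC(C)=O | intermediate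
45 | C10 PMB ether of the target | C=C1CC[C@@H]2OC(C)(C)[C@@H](OCc3ccc(OC)cc3)CC[C@@]2(C)[C@@H]1CC[C@H]1[C@]2(C)CCC(=O)C(C)(C)O[C@H]2CC[C@@]1(C)OC(C)=O | intermediate
46 | CNP0148623.1 (5S,10S,14S,16R,19S,20S,30S,33R in target-SMILES numbering) | C=C1CC[C@@H]2OC(C)(C)[C@@H](O)CC[C@@]2(C)[C@@H]1CC[C@H]1[C@]2(C)CCC(=O)C(C)(C)O[C@H]2CC[C@@]1(C)OC(C)=O | target

**Totals**

Total step count: 35. Longest linear sequence: 25 steps (steps 1, 2 and 13–35).

**Steps most likely to fail**

Step 5 (epoxide opening, left half). The hydroxyl may attack the secondary epoxide carbon C10 in a 6-exo closure to a tetrahydropyran, or the activated epoxide may rearrange by hydride shift, instead of the 7-endo attack at C7. Fallback, from 6: isomerisation of the epoxide with diethylaluminium 2,2,6,6-tetramethylpiperidide (toluene, 0 °C) gives the allylic diol F1, which keeps the C10 carbinol and carries an isopropenyl group at C7. Ring-closing metathesis as in step 7 gives the cyclohexene diol F2. Mercury(II) trifluoroacetate (CH2Cl2, K2CO3, 0 °C) then adds the C5 hydroxyl to C7 of the 1,1-disubstituted alkene (Markovnikov, 7-exo) to give the organomercurial F3. Reduction with NaBH4/NaOH gives the bicyclic oxepanol F4, and p-methoxybenzylation as in step 6 comes back to the route at 9.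

Step 15 (epoxide opening, right half). The same loss of regiocontrol may occur, and the Lewis acid may also start ketal exchange with the free hydroxyl. Fallback, from 19: the same aluminium amide isomerisation gives the allylic diol F5. Mercury(II) trifluoroacetate (CH2Cl2, K2CO3, 0 °C) closes the oxepane by Markovnikov 7-exo addition of the C30 hydroxyl to C26, the isopropenyl group reacting far faster than the vinyl group on the quaternary carbon, to give the organomercurial F6. NaBH4 demercuration comes back to the route at 20.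

Step 22 (key step). The samarium enolate may be protonated before it closes (simple debromination), the aldolate may revert by retro-aldol reaction on warming, or a non-chelated pathway may erode the cis selectivity. Fallback, from 25: the silyl ketene acetal 27 is made as in step 20 and, instead of being brominated, is treated with catalytic TMSOTf in CH2Cl2 at −78 °C. The dioxolane opens to the C33 oxocarbenium ion, which the ketene acetal attacks through the same chair with the oxygen axial (intramolecular Mukaiyama aldol addition to a ketal), giving the silylated hydroxyethyl ether F7. Methanolysis (K2CO3, MeOH) gives the 2-hydroxyethyl ether F8, Appel iodination gives the 2-iodoethyl ether F9, and zinc in ethanol fragments it reductively with loss of ethene, which comes back to the route at 30.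

Further compounds
F1 | step 5 | (5S,6S,9S)-6-ethenyl-6,10-dimethylundeca-1,10-diene-5,9-diol | C=CCC[C@H](O)[C@](C)(C=C)CC[C@H](O)C(C)=C
F2 | step 5 | cyclohexene diol: 2-methylcyclohex-3-en-1-ol carrying at C2 a (3S)-3-hydroxy-4-methylpent-4-enyl chain (C5 S, C14 as in 9) | C1=CCC[C@H](O)[C@@]1(C)CC[C@H](O)C(C)=C
F3 | step 5 | organomercurial: F4 with one C7 methyl as CH2HgOCOCF3 (C7 epimers) | C1=CCC[C@@H]2OC(C)(C[Hg]OC(=O)C(F)(F)F)[C@@H](O)CC[C@]21C
F4 | step 5 | (3S,5aS,9aS)-2,2,5a-trimethyl-2,3,4,5,5a,8,9,9a-octahydro-1-benzoxepin-3-ol | C1=CCC[C@@H]2OC(C)(C)[C@@H](O)CC[C@]21C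
F5 | step 15 | (3S,4S,7S)-4-ethenyl-4,8-dimethyl-1-(2-methyl-1,3-dioxolan-2-yl)non-8-ene-3,7-diol | CC1(CC[C@H](O)[C@](C)(C=C)CC[C@H](O)C(C)=C)OCCO1
F6 | step 15 | organomercurial: 20 with one C26 methyl as CH2HgOCOCF3 (C26 epimers) | C=C[C@]1(C)CC[C@H](O)C(C)(C[Hg]OC(=O)C(F)(F)F)O[C@H]1CCC1(C)OCCO1
F7 | step 22 | 30 with the C33 hydroxyl as its 2-(trimethylsilyloxy)ethyl ether | COC(=O)[C@H]1[C@]2(C)CC[C@H](O[Si](C)(C)C(C)(C)C)C(C)(C)O[C@H]2CC[C@@]1(C)OCCO[Si](C)(C)C
F8 | step 22 | 30 with the C33 hydroxyl as its 2-hydroxyethyl ether | COC(=O)[C@H]1[C@]2(C)CC[C@H](O[Si](C)(C)C(C)(C)C)C(C)(C)O[C@H]2CC[C@@]1(C)OCCO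
F9 | step 22 | 30 with the C33 hydroxyl as its 2-iodoethyl ether | COC(=O)[C@H]1[C@]2(C)CC[C@H](O[Si](C)(C)C(C)(C)C)C(C)(C)O[C@H]2CC[C@@]1(C)OCCI
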